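# Proposed synthesis of CNP0503951.0 (compound 32) by vinylketene–ynol ether benzannulation of ring A

## Analysis of the target

Compound 32 is a linear tridepside in which three orsellinate-type benzene rings (A, B and C) are joined by two aryl ester bonds: the C1 carboxyl of ring A is esterified by O4 of ring B, and the C1 carboxyl of ring B by O4 of ring C. In every ring C1 carries the carboxyl carbon, C2 and C4 carry oxygen and C6 carries a methyl group; ring C is a methyl ester with a C2 methyl ether, ring B has a free C2 hydroxyl, and ring A has free hydroxyls at C2 and C4. There is no stereocentre and no fused ring, so the problems are regiochemical and chemoselective only. The sensitive groups are the two aryl benzoate links (open to acyl transfer, to base and to photo-Fries cleavage under short-wavelength light), the methyl ester and the three free phenols. The difficulty is twofold: each aryl ester joins a phenol oxygen to a carbonyl flanked by two ortho substituents, and six similar oxygen atoms must end in three different states (one methyl ether, two acylated, three free). The strategy rests on ring A: C1 with its ester carbonyl, C6 with its methyl group and C5 map onto an ester-bearing isopropenylketene whose carbonyl carbon becomes C4 with its hydroxyl, and C2–C3 map onto a silyloxyethyne. Ring A can therefore be grown on O4 of ring B with the hindered ester already in place and with O2 (silylated) and O4 (free) differentiated from the start.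

## Retrosynthetic reasoning

**32 to 31.** The last operation is removal of two silyl groups, one on O2 of ring A and one on O2 of ring B. Carrying both phenols as the same silyl ether means a single fluoride treatment finishes the synthesis, and no ester or ether has to be touched.

**31 to 21 and 26.** Ring A is taken apart at four bonds: C1–C6, C1–C2, C3–C4 and C4–C5. This leaves diazo ketoester 21, in which the ring B oxygen already carries the future C1 carboxyl group, and silyloxyalkyne 26, which supplies C2 with its oxygen and C3. The cut is made here and not at the ester C–O bond because the ester is then formed on an unhindered acyl unit long before the ring exists. In the forward direction 21 must rearrange to acylketene 27, add 26 to give cyclobutenone 28, open to dienylketene 29 and close to cyclohexadienone 30, which tautomerizes to 31. The polarity of 26 puts the silyloxy group at C2 and the ketene oxygen at C4.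

**26 to 22.** The ynol ether is cut at its C–O and O–Si bonds, back to acetylene 22, the electrophilic oxygen source 23 and silyl triflate 11. In the forward direction acetylide 24 is oxygenated to ynolate 25, which is silylated on oxygen, so the two-carbon unit is made in one flask.

**21 to 18 and 19.** The bond between the diazo carbon and the ketone carbon is cut, which gives diazoacetate 18 and methacrolein 19. Aldehyde 19 supplies C4, C5, C6 and the methyl group of ring A. An aldol-type addition to carbinol 20 followed by oxidation recreates the ketone.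

**18 to 15, and 15 to 13 and 14.** The diazo group is traced back to a bromide, exchanged by means of hydrazine 16 through adduct 17. Bromoacetate 15 is cut at its ester C–O bond into phenol 13 and bromoacetyl bromide 14. The acylation occurs at the only free hydroxyl of 13 and meets no steric problem.

**13 to 12 to 10.** Two protecting-group changes separate 13 from 10. Going backwards, the free O4 of ring B in 13 is masked as the benzyl ether of 12, and the silyl ether on O2 of ring B in 12 is removed to give 10. In the forward direction 10 is silylated with 11 and 12 is then hydrogenolysed. The silyl ether keeps the ring B phenol out of the base-mediated steps and away from the ketene.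

**10 to 8 and 6.** The one aryl ester bond made by esterification, between the ring B carbonyl and O4 of ring C, is cut here. Acid 8 is activated as mixed anhydride 9 and acylates the single hydroxyl of phenol 6; the chelated O2–H of 8 stays out of the reaction.

**8 and 6 to 3, and 3 to 1.** Both partners derive from monobenzyl ether 3: hydrolysis with 7 gives 8, and methylation with 4 to give 5, followed by debenzylation, gives 6. Ether 3 comes from methyl orsellinate 1 and benzyl bromide 2, using the higher reactivity of the unchelated O4.

## Alternatives that were turned down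

**Alternative 1:** One orsellinate ring is cut at C1–C6 and C3–C4, which leads back to methyl acetoacetate A1 and methyl (E)-but-2-enoate A2. Under alkoxide base the enolate of A1 adds to A2 in a Michael reaction that forms C1–C6, and Dieckmann condensation then forms C3–C4 and closes the ring to methyl 6-methyl-2,4-dioxocyclohexane-1-carboxylate A3. Dehydrogenation of A3 gives methyl orsellinate A4, which is the same compound as 1.
- For: the chemistry is classical, cheap and scalable, A1 and A2 are commodity esters, and the stereocentres of A3 are erased on aromatization. On robustness it is clearly stronger than the route chosen here.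
- Against: it spends two or three steps, including an aromatization that tends to over-halogenate, to reach A4, a compound that can be bought. It answers neither the hindered ester bonds nor the differentiation of the oxygens.
- Comparison: it is a way to a starting material, not to the tridepside. The chosen strategy places its ring construction where it removes a hindered esterification.

**Alternative 2:** Ring C is cut at C5–C6 and C3–C4, which leads back to methyl 4-methoxy-6-methyl-2-oxo-2H-pyran-5-carboxylate A5 and 1,1-bis(trimethylsilyloxy)ethene A6. On heating, A6 adds across the diene of A5, the bridged adduct loses its lactone bridge and one silyloxy group, and work-up frees the C4 hydroxyl to give methyl 4-hydroxy-2-methoxy-6-methylbenzoate A7, which is the same compound as 6.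
- For: the methyl ether at C2 and the free hydroxyl at C4 are set apart in one operation. On this point it is stronger than the three steps used here for 6.
- Against: A5 is not a stock compound and needs its own multistep preparation. Its 4-methoxy group makes it a poorer electron-deficient diene and its C6 is fully substituted, so forcing temperatures are expected, at which A6 is unstable. Only the simplest ring is built; both depside bonds and rings A and B remain.
- Comparison: once A5 has to be made, the count to A7 is no shorter than benzylation, methylation and hydrogenolysis of 1, and the first of those steps also serves ring B.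

**Alternative 3:** Ring B is cut at C1–C2 and C5–C6, which leads back to 1-methoxy-1,3-bis(trimethylsilyloxy)buta-1,3-diene A8 and the but-2-ynoate of the ring C phenol, methyl 4-(but-2-ynoyloxy)-2-methoxy-6-methylbenzoate A9. Thermal cycloaddition of A8 to A9, followed by acidic work-up with loss of the methoxy and silyl groups, would give methyl 4-[(2,4-dihydroxy-6-methylbenzoyl)oxy]-2-methoxy-6-methylbenzoate A10.
- For: it shares the logic of the chosen route, since the hindered aryl ester exists before the ring does, and its reaction type has better precedent. It could be repeated on O4 of A10 to make ring A, so it is as strong or stronger on precedent and on protecting-group economy.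
- Against: A9 is a β-methyl ynoate with one activating group and therefore a weak dienophile. A8 is strongly nucleophilic, can attack the activated aryl ester carbonyl or stop at conjugate addition, and degrades on prolonged heating. In a second round two aryl esters would face that nucleophile, and O2 and O4 of the new ring would differ only by hydrogen bonding.
- Comparison: the chosen strategy builds the ring with neutral, non-nucleophilic intermediates near room temperature and delivers O2 and O4 of ring A in chemically different states. The price is a ketene type that is untested in this cascade.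

Key step: step 12

Remarks on the chemistry:
- Ring positions are numbered as in the analysis (C1 carboxyl-bearing, C2 and C4 oxygen-bearing, C6 methyl-bearing).
- In short names "Ar" is the aryl group of phenol 13 (13 = ArOH), so that "Ar bromoacetate" is the bromoacetic ester of 13.
- (Triisopropylsilyloxy)ethyne is assumed not to be purchasable and is prepared in step 11.
- Compounds 20 and 28 are racemic and their stereocentres do not persist.

## Route

Step 1
Reactants: 1 methyl orsellinate (methyl 2,4-dihydroxy-6-methylbenzoate); 2 benzyl bromide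
Product: 3 methyl 4-(benzyloxy)-2-hydroxy-6-methylbenzoate
Conditions: BnBr (1.05 equiv), K2CO3, acetone, reflux
Reagents that add atoms: benzyl bromide, BrCc1ccccc1
Why: Williamson etherification; the C4 hydroxyl is the more acidic and accessible one, whereas the C2 hydroxyl is tied up in a hydrogen bond to the ester carbonyl, so one equivalent of halide should alkylate O4 selectively.

Step 2
Reactants: 3 methyl 4-(benzyloxy)-2-hydroxy-6-methylbenzoate; 4 iodomethane
Product: 5 methyl 4-(benzyloxy)-2-methoxy-6-methylbenzoate
Conditions: MeI, K2CO3, DMF, 50 °C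
Reagents that add atoms: iodomethane, CI
Why: Williamson methylation of the remaining chelated phenol under more forcing conditions; with O4 blocked only O2 can react, which fixes the methyl ether of ring C.

Step 3
Reactants: 5 methyl 4-(benzyloxy)-2-methoxy-6-methylbenzoate
Product: 6 methyl 4-hydroxy-2-methoxy-6-methylbenzoate
Conditions: H2 (1 atm), 10% Pd/C, EtOAc, rt
Reagents that add atoms: none
Why: Hydrogenolysis of the benzyl ether frees O4 of ring C; the methyl ester and methyl ether are inert under these neutral conditions.

Step 4
Reactants: 3 methyl 4-(benzyloxy)-2-hydroxy-6-methylbenzoate; 7 potassium hydroxide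
Product: 8 4-(benzyloxy)-2-hydroxy-6-methylbenzoic acid
Conditions: KOH, DMSO–H2O, 80 °C; then cold aq. HCl to pH 2
Reagents that add atoms: potassium hydroxide, [K+].[OH-]
Why: Saponification of a di-ortho-substituted benzoate needs hydroxide in a dipolar aprotic medium; the benzyl ether is inert, and acidification in the cold avoids decarboxylation of the electron-rich acid.

Step 5
Reactants: 8 4-(benzyloxy)-2-hydroxy-6-methylbenzoic acid; 6 methyl 4-hydroxy-2-methoxy-6-methylbenzoate
Product: 10 methyl 4-{[4-(benzyloxy)-2-hydroxy-6-methylbenzoyl]oxy}-2-methoxy-6-methylbenzoate, via mixed trifluoroacetic anhydride 9 (not isolated)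
Conditions: (CF3CO)2O, toluene, rt; aq. NaHCO3 work-up
Reagents that add atoms: methyl 4-hydroxy-2-methoxy-6-methylbenzoate (6), COC(=O)c1c(C)cc(O)cc1OC
Why: Mixed-anhydride esterification as used for depsides; the acid is activated as its acyl trifluoroacetate and acylates the single free hydroxyl of 6, while the C2 hydroxyl of 8, hydrogen-bonded to its own carbonyl, should not compete.

Step 6
Reactants: 10 methyl 4-{[4-(benzyloxy)-2-hydroxy-6-methylbenzoyl]oxy}-2-methoxy-6-methylbenzoate; 11 triisopropylsilyl trifluoromethanesulfonate
Product: 12 methyl 4-{[4-(benzyloxy)-6-methyl-2-(triisopropylsilyloxy)benzoyl]oxy}-2-methoxy-6-methylbenzoate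
Conditions: TIPSOTf, 2,6-lutidine, CH2Cl2, 0 °C to rt
Reagents that add atoms: triisopropylsilyl trifluoromethanesulfonate, CC(C)[Si](OS(=O)(=O)C(F)(F)F)(C(C)C)C(C)C
Why: O-Silylation with a silyl triflate and a hindered pyridine base is forceful enough for a phenol hydrogen-bonded to the neighbouring ester; this hydroxyl would otherwise consume base in steps 9 and 10 and trap the ketene of step 12.

Step 7
Reactants: 12 methyl 4-{[4-(benzyloxy)-6-methyl-2-(triisopropylsilyloxy)benzoyl]oxy}-2-methoxy-6-methylbenzoate
Product: 13 methyl 4-{[4-hydroxy-6-methyl-2-(triisopropylsilyloxy)benzoyl]oxy}-2-methoxy-6-methylbenzoate (ArOH)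
Conditions: H2 (1 atm), 10% Pd/C, EtOAc, rt
Reagents that add atoms: none
Why: Hydrogenolysis of the benzyl ether; the aryl ester, the aryl silyl ether and the methyl ester are untouched under neutral conditions, so only O4 of ring B is freed.

Step 8
Reactants: 13 methyl 4-{[4-hydroxy-6-methyl-2-(triisopropylsilyloxy)benzoyl]oxy}-2-methoxy-6-methylbenzoate; 14 bromoacetyl bromide
Product: 15 methyl 4-{[4-(2-bromoacetoxy)-6-methyl-2-(triisopropylsilyloxy)benzoyl]oxy}-2-methoxy-6-methylbenzoate (Ar bromoacetate)
Conditions: BrCH2COBr, pyridine, CH2Cl2, −10 °C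
Reagents that add atoms: bromoacetyl bromide, BrCC(Br)=O
Why: O-Acylation of the only free phenol; the acyl bromide reacts far faster at its carbonyl than at the CH2Br carbon, and the low temperature limits quaternization of pyridine.

Step 9
Reactants: 15 Ar bromoacetate; 16 N,N'-bis(p-toluenesulfonyl)hydrazine
Product: 18 methyl 4-{[4-(2-diazoacetoxy)-6-methyl-2-(triisopropylsilyloxy)benzoyl]oxy}-2-methoxy-6-methylbenzoate (Ar diazoacetate), via N-alkylated ditosylhydrazide 17 (not isolated)
Conditions: TsNHNHTs, DBU, THF, 0 °C
Reagents that add atoms: N,N'-bis(p-toluenesulfonyl)hydrazine, Cc1ccc(cc1)S(=O)(=O)NNS(=O)(=O)c1ccc(C)cc1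
Why: Bromide-to-diazo exchange; the hydrazide anion displaces bromide (SN2) and DBU then eliminates two sulfinate groups to leave the diazoacetate, under brief cold conditions that the hindered depside ester and the silyl ether should tolerate.

Step 10
Reactants: 18 Ar diazoacetate; 19 methacrolein
Product: 21 methyl 4-{[4-(2-diazo-4-methyl-3-oxopent-4-enoyloxy)-6-methyl-2-(triisopropylsilyloxy)benzoyl]oxy}-2-methoxy-6-methylbenzoate (Ar 2-diazo-4-methyl-3-oxopent-4-enoate), via diazo hydroxy ester 20 (not isolated)
Conditions: methacrolein, DBU (0.2 equiv), DMSO, rt; then IBX, rt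
Reagents that add atoms: methacrolein, CC(=C)C=O
Why: Amidine-catalysed aldol-type 1,2-addition of the diazoacetate C–H to the aldehyde gives the racemic carbinol, whose stereocentre is removed at once by IBX oxidation of the allylic alcohol in the same flask; the diazo group is inert to IBX.

Step 11
Reactants: 22 acetylene; 23 tert-butyl hydroperoxide; 11 triisopropylsilyl trifluoromethanesulfonate
Product: 26 (triisopropylsilyloxy)ethyne, via lithium acetylide 24 (not isolated), via lithium ethynolate 25 (not isolated)
Conditions: n-BuLi, THF, −78 °C; t-BuOOLi (from t-BuOOH and LiN(SiMe3)2, THF, −78 °C), −78 to −20 °C; TIPSOTf, −78 to 0 °C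
Reagents that add atoms: tert-butyl hydroperoxide, CC(C)(C)OO; triisopropylsilyl trifluoromethanesulfonate, CC(C)[Si](OS(=O)(=O)C(F)(F)F)(C(C)C)C(C)C
Why: Electrophilic oxygenation of a lithium acetylide by lithium tert-butyl peroxide gives the ynolate, which the bulky, oxophilic silyl triflate should silylate on oxygen; this one-flask route from terminal alkynes to triisopropylsilyl ynol ethers is applied here to acetylene itself and kept cold so that the monolithium acetylide does not disproportionate.

Step 12
Reactants: 21 Ar 2-diazo-4-methyl-3-oxopent-4-enoate; 26 (triisopropylsilyloxy)ethyne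
Product: 31 methyl 4-{[4-{[4-hydroxy-6-methyl-2-(triisopropylsilyloxy)benzoyl]oxy}-6-methyl-2-(triisopropylsilyloxy)benzoyl]oxy}-2-methoxy-6-methylbenzoate, via acylketene 27 (not isolated), via cyclobutenone 28 (not isolated), via dienylketene 29 (not isolated), via cyclohexadienone 30 (not isolated)
Conditions: 26 (3 equiv), hν (365 nm LED), degassed toluene, 20 °C; then 80 °C
Reagents that add atoms: (triisopropylsilyloxy)ethyne (26), C#CO[Si](C(C)C)(C(C)C)C(C)C
Why: Proposed new method: irradiation at 365 nm, a wavelength at which the aryl benzoate links should not absorb, expels dinitrogen from 21 and the isopropenyl group shifts from the ketone carbon to the former diazo carbon (Wolff rearrangement, C1–C6) to give acylketene 27; the nearest established reaction type is the Danheiser benzannulation, in which a vinylketene made from a cyclobutenone or by photochemical Wolff rearrangement of an unsaturated diazo ketone combines with an alkoxy- or silyloxyalkyne, and what is untested there is a ketene that carries an ester group on its α-carbon and stems from a diazo ketoester. In the [2+2] cycloaddition the unsubstituted, nucleophilic carbon of 26 attacks the carbonyl carbon of 27 (C3–C4) and the silyloxy-bearing carbon closes onto the α-carbon (C1–C2), which gives 3-silyloxycyclobutenone 28. Thermal conrotatory four-electron opening of 28 leads to dienylketene 29, and ring A is then closed as a six-membered carbocycle by disrotatory six-electron electrocyclization between the ketene carbon and the isopropenyl CH2 (C4–C5); the resulting cyclohexadienone 30 enolizes to phenol 31. No stereocentre is formed in 31, and the quaternary centre of 28 disappears on ring opening. The regiochemistry rests on the polarity of the ynol ether, which puts the silyloxy group at C2 next to the ester and leaves the former ketene oxygen as the free C4 hydroxyl. The step needs periselectivity for [2+2] across the ketene C=C over hetero-[4+2] through the ester carbonyl; an aryloxycarbonyl oxygen is a weaker nucleophilic terminus than a ketone oxygen, and the nonpolar solvent is chosen to shorten the life of any zwitterion that could close through oxygen. It also needs the isopropenyl group, not the ester, to lie cis to the ketene in 29; since the opening of 28 is reversible, the productive Z isomer should be drained by the irreversible electrocyclization. The excess of 26 is meant to keep 27 from being trapped by the phenol of 31 as it accumulates.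

Step 13
Reactants: 31 methyl 4-{[4-{[4-hydroxy-6-methyl-2-(triisopropylsilyloxy)benzoyl]oxy}-6-methyl-2-(triisopropylsilyloxy)benzoyl]oxy}-2-methoxy-6-methylbenzoate
Product: 32 methyl 4-{[4-{[2,4-dihydroxy-6-methylbenzoyl]oxy}-2-hydroxy-6-methylbenzoyl]oxy}-2-methoxy-6-methylbenzoate (CNP0503951.0)
Conditions: HF·pyridine, THF–pyridine, 0 °C to rt
Reagents that add atoms: none
Why: Fluoride-driven cleavage of both aryl silyl ethers under buffered acidic conditions, which should leave the aryl esters, the methyl ester and the methyl ether intact and avoid the phenoxide-mediated acyl transfer that a basic fluoride source could cause.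

## Compound list

1 | methyl orsellinate (methyl 2,4-dihydroxy-6-methylbenzoate) | COC(=O)c1c(C)cc(O)cc1O | starting material
2 | benzyl bromide | BrCc1ccccc1 | starting material
3 | methyl 4-(benzyloxy)-2-hydroxy-6-methylbenzoate | COC(=O)c1c(C)cc(OCc2ccccc2)cc1O | intermediate
4 | iodomethane | CI | starting material
5 | methyl 4-(benzyloxy)-2-methoxy-6-methylbenzoate | COC(=O)c1c(C)cc(OCc2ccccc2)cc1OC | intermediate
6 | methyl 4-hydroxy-2-methoxy-6-methylbenzoate | COC(=O)c1c(C)cc(O)cc1OC | intermediate
7 | potassium hydroxide | [K+].[OH-] | starting material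
8 | 4-(benzyloxy)-2-hydroxy-6-methylbenzoic acid | OC(=O)c1c(C)cc(OCc2ccccc2)cc1O | intermediate
9 | 4-(benzyloxy)-2-hydroxy-6-methylbenzoic trifluoroacetic anhydride (not isolated) | O=C(OC(=O)C(F)(F)F)c1c(C)cc(OCc2ccccc2)cc1O | intermediate
10 | methyl 4-{[4-(benzyloxy)-2-hydroxy-6-methylbenzoyl]oxy}-2-methoxy-6-methylbenzoate | COC(=O)c1c(C)cc(OC(=O)c2c(C)cc(OCc3ccccc3)cc2O)cc1OC | intermediate
11 | triisopropylsilyl trifluoromethanesulfonate | CC(C)[Si](OS(=O)(=O)C(F)(F)F)(C(C)C)C(C)C | starting material
12 | methyl 4-{[4-(benzyloxy)-6-methyl-2-(triisopropylsilyloxy)benzoyl]oxy}-2-methoxy-6-methylbenzoate | COC(=O)c1c(C)cc(OC(=O)c2c(C)cc(OCc3ccccc3)cc2O[Si](C(C)C)(C(C)C)C(C)C)cc1OC | intermediate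
13 | methyl 4-{[4-hydroxy-6-methyl-2-(triisopropylsilyloxy)benzoyl]oxy}-2-methoxy-6-methylbenzoate (ArOH) | COC(=O)c1c(C)cc(OC(=O)c2c(C)cc(O)cc2O[Si](C(C)C)(C(C)C)C(C)C)cc1OC | intermediate
14 | bromoacetyl bromide | BrCC(Br)=O | starting material
15 | methyl 4-{[4-(2-bromoacetoxy)-6-methyl-2-(triisopropylsilyloxy)benzoyl]oxy}-2-methoxy-6-methylbenzoate (Ar bromoacetate) | COC(=O)c1c(C)cc(OC(=O)c2c(C)cc(OC(=O)CBr)cc2O[Si](C(C)C)(C(C)C)C(C)C)cc1OC | intermediate
16 | N,N'-bis(p-toluenesulfonyl)hydrazine | Cc1ccc(cc1)S(=O)(=O)NNS(=O)(=O)c1ccc(C)cc1 | starting material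
17 | Ar 2-[1,2-bis(p-toluenesulfonyl)hydrazinyl]acetate (not isolated) | COC(=O)c1c(C)cc(OC(=O)c2c(C)cc(OC(=O)CN(NS(=O)(=O)c3ccc(C)cc3)S(=O)(=O)c3ccc(C)cc3)cc2O[Si](C(C)C)(C(C)C)C(C)C)cc1OC | intermediate
18 | methyl 4-{[4-(2-diazoacetoxy)-6-methyl-2-(triisopropylsilyloxy)benzoyl]oxy}-2-methoxy-6-methylbenzoate (Ar diazoacetate) | COC(=O)c1c(C)cc(OC(=O)c2c(C)cc(OC(=O)C=[N+]=[N-])cc2O[Si](C(C)C)(C(C)C)C(C)C)cc1OC | intermediate
19 | methacrolein | CC(=C)C=O | starting material
20 | Ar 2-diazo-3-hydroxy-4-methylpent-4-enoate (racemic, not isolated) | COC(=O)c1c(C)cc(OC(=O)c2c(C)cc(OC(=O)C(=[N+]=[N-])C(O)C(C)=C)cc2O[Si](C(C)C)(C(C)C)C(C)C)cc1OC | intermediate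
21 | Ar 2-diazo-4-methyl-3-oxopent-4-enoate | COC(=O)c1c(C)cc(OC(=O)c2c(C)cc(OC(=O)C(=[N+]=[N-])C(=O)C(C)=C)cc2O[Si](C(C)C)(C(C)C)C(C)C)cc1OC | intermediate
22 | acetylene | C#C | starting material
23 | tert-butyl hydroperoxide | CC(C)(C)OO | starting material
24 | lithium acetylide (not isolated) | [Li]C#C | intermediate
25 | lithium ethynolate (not isolated) | [Li]OC#C | intermediate
26 | (triisopropylsilyloxy)ethyne | C#CO[Si](C(C)C)(C(C)C)C(C)C | intermediate
27 | Ar 3-methyl-2-(oxomethylidene)but-3-enoate, the (aryloxycarbonyl)(isopropenyl)ketene (not isolated) | COC(=O)c1c(C)cc(OC(=O)c2c(C)cc(OC(=O)C(=C=O)C(C)=C)cc2O[Si](C(C)C)(C(C)C)C(C)C)cc1OC | intermediate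
28 | Ar 4-oxo-1-(prop-1-en-2-yl)-2-(triisopropylsilyloxy)cyclobut-2-ene-1-carboxylate (racemic, not isolated) | COC(=O)c1c(C)cc(OC(=O)c2c(C)cc(OC(=O)C3(C(C)=C)C(=O)C=C3O[Si](C(C)C)(C(C)C)C(C)C)cc2O[Si](C(C)C)(C(C)C)C(C)C)cc1OC | intermediate
29 | Ar (2Z)-5-oxo-2-(prop-1-en-2-yl)-3-(triisopropylsilyloxy)penta-2,4-dienoate (not isolated) | COC(=O)c1c(C)cc(OC(=O)c2c(C)cc(OC(=O)/C(C(C)=C)=C(/C=C=O)O[Si](C(C)C)(C(C)C)C(C)C)cc2O[Si](C(C)C)(C(C)C)C(C)C)cc1OC | intermediate
30 | Ar 2-methyl-4-oxo-6-(triisopropylsilyloxy)cyclohexa-1,5-diene-1-carboxylate (not isolated) | COC(=O)c1c(C)cc(OC(=O)c2c(C)cc(OC(=O)C3=C(C)CC(=O)C=C3O[Si](C(C)C)(C(C)C)C(C)C)cc2O[Si](C(C)C)(C(C)C)C(C)C)cc1OC | intermediate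
31 | methyl 4-{[4-{[4-hydroxy-6-methyl-2-(triisopropylsilyloxy)benzoyl]oxy}-6-methyl-2-(triisopropylsilyloxy)benzoyl]oxy}-2-methoxy-6-methylbenzoate | COC(=O)c1c(C)cc(OC(=O)c2c(C)cc(OC(=O)c3c(C)cc(O)cc3O[Si](C(C)C)(C(C)C)C(C)C)cc2O[Si](C(C)C)(C(C)C)C(C)C)cc1OC | intermediate
32 | methyl 4-{[4-{[2,4-dihydroxy-6-methylbenzoyl]oxy}-2-hydroxy-6-methylbenzoyl]oxy}-2-methoxy-6-methylbenzoate (CNP0503951.0) | COC(=O)c1c(C)cc(OC(=O)c2c(C)cc(OC(=O)c3c(C)cc(O)cc3O)cc2O)cc1OC | target

## Step count and least certain steps

Total step count: 13. Longest linear sequence: 11 steps (1, 2, 3, 5, 6, 7, 8, 9, 10, 12, 13). Step 4 (acid 8 from the shared ether 3) and step 11 (ynol ether 26) are side branches that join at steps 5 and 12.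

**Step 12 (key step, the one carrying the new method).**
- What may go wrong: closure through the ester carbonyl oxygen instead of through carbon, either at the stage of ketene 27 plus alkyne (hetero-[4+2] in place of [2+2]) or at dienylketene 29 if the ester and not the isopropenyl group lies next to the ketene. Further risks are capture of 27 by the phenolic product and photo-Fries cleavage of the aryl esters if shorter wavelengths reach the sample.
- Why: the ester-substituted ketene is a heterodiene as well as a ketene, and this ketene type is untested in the cascade.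
- Fallback (known chemistry): ring A is attached by the same mixed-anhydride esterification as in step 5. It sets out from phenol 13 and acid 8. Trifluoroacetic anhydride in toluene should give methyl 4-{[4-{[4-(benzyloxy)-2-hydroxy-6-methylbenzoyl]oxy}-6-methyl-2-(triisopropylsilyloxy)benzoyl]oxy}-2-methoxy-6-methylbenzoate F1 through anhydride 9. Hydrogenolysis over Pd/C should give methyl 4-{[4-{[2,4-dihydroxy-6-methylbenzoyl]oxy}-6-methyl-2-(triisopropylsilyloxy)benzoyl]oxy}-2-methoxy-6-methylbenzoate F2, and HF·pyridine removes the silyl group, coming back to the route at 32.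

**Step 11.**
- What may go wrong: disproportionation of the monolithium acetylide to the dilithium salt before it is oxygenated, and silylation of the unsubstituted ynolate at carbon instead of oxygen, which would lead to a silylketene.
- Why: the parent acetylide is less stable and the parent ynolate less hindered at carbon than the substituted cases for which the method is established.
- Fallback: the silyl ynol ether is replaced by an alkyl ynol ether made by elimination chemistry, and the ring A C2 oxygen is then carried as a tert-butyl ether. It sets out from diazo ketoester 21.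
  - KOt-Bu and trichloroethylene should give tert-butyl (E)-1,2-dichlorovinyl ether F3. Two equivalents of n-BuLi convert it into lithium tert-butoxyacetylide F4, and protonation gives tert-butoxyethyne F5.
  - Irradiation of 21 with F5 as in step 12 should pass through ketene 27, Ar 2-(tert-butoxy)-4-oxo-1-(prop-1-en-2-yl)cyclobut-2-ene-1-carboxylate F6, Ar (2Z)-3-(tert-butoxy)-5-oxo-2-(prop-1-en-2-yl)penta-2,4-dienoate F7 and Ar 6-(tert-butoxy)-2-methyl-4-oxocyclohexa-1,5-diene-1-carboxylate F8. The product would be methyl 4-{[4-{[2-(tert-butoxy)-4-hydroxy-6-methylbenzoyl]oxy}-6-methyl-2-(triisopropylsilyloxy)benzoyl]oxy}-2-methoxy-6-methylbenzoate F9.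
  - HF·pyridine should then give methyl 4-{[4-{[2-(tert-butoxy)-4-hydroxy-6-methylbenzoyl]oxy}-2-hydroxy-6-methylbenzoyl]oxy}-2-methoxy-6-methylbenzoate F10, and trifluoroacetic acid in CH2Cl2 cleaves the tert-butyl ether, coming back to the route at 32.

**Step 10.**
- What may go wrong: 1,3-dipolar cycloaddition of the diazo group to the electron-poor C=C of methacrolein in competition with the aldol-type addition, and base-induced oligomerization of the enone product while DBU is still present.
- Why: both partners are bifunctional, and the product is a Michael acceptor.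
- Fallback: the C–C bond is made before the diazo group is introduced. It sets out from bromoacetate 15. Zinc in THF with methacrolein 19 (Reformatsky reaction) should give, through the bromozinc enolate of the Ar acetate F11, Ar 3-hydroxy-4-methylpent-4-enoate F12. Dess–Martin periodinane oxidizes it to Ar 4-methyl-3-oxopent-4-enoate F13, and Regitz diazo transfer with 4-acetamidobenzenesulfonyl azide and triethylamine comes back to the route at 21.

**Step 9.**
- What may go wrong: loss of the aryloxide from the activated aryl bromoacetate or diazoacetate under excess amidine base (acyl transfer to the base or elimination to a ketene), and N-alkylation of DBU by the bromide.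
- Why: an aryl ester of an α-substituted acetic acid is a far better acyl donor than the alkyl esters for which this exchange is routine.
- Fallback: the diazoacetyl unit is introduced in one acylation without an alkyl bromide. It sets out from phenol 13. Glyoxylic acid chloride p-toluenesulfonylhydrazone and N,N-dimethylaniline in CH2Cl2 at 0 °C should give Ar (2E)-2-[(p-toluenesulfonyl)hydrazono]acetate F14, and triethylamine in the same flask eliminates sulfinate, coming back to the route at 18.

## Further compounds

F1 | step 12 | methyl 4-{[4-{[4-(benzyloxy)-2-hydroxy-6-methylbenzoyl]oxy}-6-methyl-2-(triisopropylsilyloxy)benzoyl]oxy}-2-methoxy-6-methylbenzoate | COC(=O)c1c(C)cc(OC(=O)c2c(C)cc(OC(=O)c3c(C)cc(OCc4ccccc4)cc3O)cc2O[Si](C(C)C)(C(C)C)C(C)C)cc1OC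
F2 | step 12 | methyl 4-{[4-{[2,4-dihydroxy-6-methylbenzoyl]oxy}-6-methyl-2-(triisopropylsilyloxy)benzoyl]oxy}-2-methoxy-6-methylbenzoate | COC(=O)c1c(C)cc(OC(=O)c2c(C)cc(OC(=O)c3c(C)cc(O)cc3O)cc2O[Si](C(C)C)(C(C)C)C(C)C)cc1OC
F3 | step 11 | tert-butyl (E)-1,2-dichlorovinyl ether | Cl/C=C(/Cl)OC(C)(C)C
F4 | step 11 | lithium tert-butoxyacetylide | [Li]C#COC(C)(C)C
F5 | step 11 | tert-butoxyethyne | C#COC(C)(C)C
F6 | step 11 | Ar 2-(tert-butoxy)-4-oxo-1-(prop-1-en-2-yl)cyclobut-2-ene-1-carboxylate (racemic) | COC(=O)c1c(C)cc(OC(=O)c2c(C)cc(OC(=O)C3(C(C)=C)C(=O)C=C3OC(C)(C)C)cc2O[Si](C(C)C)(C(C)C)C(C)C)cc1OC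
F7 | step 11 | Ar (2Z)-3-(tert-butoxy)-5-oxo-2-(prop-1-en-2-yl)penta-2,4-dienoate | COC(=O)c1c(C)cc(OC(=O)c2c(C)cc(OC(=O)/C(C(C)=C)=C(/C=C=O)OC(C)(C)C)cc2O[Si](C(C)C)(C(C)C)C(C)C)cc1OC
F8 | step 11 | Ar 6-(tert-butoxy)-2-methyl-4-oxocyclohexa-1,5-diene-1-carboxylate | COC(=O)c1c(C)cc(OC(=O)c2c(C)cc(OC(=O)C3=C(C)CC(=O)C=C3OC(C)(C)C)cc2O[Si](C(C)C)(C(C)C)C(C)C)cc1OC
F9 | step 11 | methyl 4-{[4-{[2-(tert-butoxy)-4-hydroxy-6-methylbenzoyl]oxy}-6-methyl-2-(triisopropylsilyloxy)benzoyl]oxy}-2-methoxy-6-methylbenzoate | COC(=O)c1c(C)cc(OC(=O)c2c(C)cc(OC(=O)c3c(C)cc(O)cc3OC(C)(C)C)cc2O[Si](C(C)C)(C(C)C)C(C)C)cc1OC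
F10 | step 11 | methyl 4-{[4-{[2-(tert-butoxy)-4-hydroxy-6-methylbenzoyl]oxy}-2-hydroxy-6-methylbenzoyl]oxy}-2-methoxy-6-methylbenzoate | COC(=O)c1c(C)cc(OC(=O)c2c(C)cc(OC(=O)c3c(C)cc(O)cc3OC(C)(C)C)cc2O)cc1OC
F11 | step 10 | bromozinc enolate of the Ar acetate (Reformatsky reagent from 15) | COC(=O)c1c(C)cc(OC(=O)c2c(C)cc(OC(=O)C[Zn]Br)cc2O[Si](C(C)C)(C(C)C)C(C)C)cc1OC
F12 | step 10 | Ar 3-hydroxy-4-methylpent-4-enoate (racemic) | COC(=O)c1c(C)cc(OC(=O)c2c(C)cc(OC(=O)CC(O)C(C)=C)cc2O[Si](C(C)C)(C(C)C)C(C)C)cc1OC
F13 | step 10 | Ar 4-methyl-3-oxopent-4-enoate | COC(=O)c1c(C)cc(OC(=O)c2c(C)cc(OC(=O)CC(=O)C(C)=C)cc2O[Si](C(C)C)(C(C)C)C(C)C)cc1OC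
F14 | step 9 | Ar (2E)-2-[(p-toluenesulfonyl)hydrazono]acetate | COC(=O)c1c(C)cc(OC(=O)c2c(C)cc(OC(=O)/C=N/NS(=O)(=O)c3ccc(C)cc3)cc2O[Si](C(C)C)(C(C)C)C(C)C)cc1OC
A1 | alternative 1 | methyl acetoacetate | COC(=O)CC(C)=O
A2 | alternative 1 | methyl (E)-but-2-enoate | COC(=O)/C=C/C
A3 | alternative 1 | methyl 6-methyl-2,4-dioxocyclohexane-1-carboxylate (racemic) | COC(=O)C1C(C)CC(=O)CC1=O
A4 | alternative 1 | methyl orsellinate (identical with 1) | COC(=O)c1c(C)cc(O)cc1O
A5 | alternative 2 | methyl 4-methoxy-6-methyl-2-oxo-2H-pyran-5-carboxylate | COC(=O)C1=C(C)OC(=O)C=C1OC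
A6 | alternative 2 | 1,1-bis(trimethylsilyloxy)ethene | C=C(O[Si](C)(C)C)O[Si](C)(C)C
A7 | alternative 2 | methyl 4-hydroxy-2-methoxy-6-methylbenzoate (identical with 6) | COC(=O)c1c(C)cc(O)cc1OC
A8 | alternative 3 | 1-methoxy-1,3-bis(trimethylsilyloxy)buta-1,3-diene (geometry at C1=C2 not defined) | COC(O[Si](C)(C)C)=CC(=C)O[Si](C)(C)C
A9 | alternative 3 | methyl 4-(but-2-ynoyloxy)-2-methoxy-6-methylbenzoate | COC(=O)c1c(C)cc(OC(=O)C#CC)cc1OC
A10 | alternative 3 | methyl 4-[(2,4-dihydroxy-6-methylbenzoyl)oxy]-2-methoxy-6-methylbenzoate | COC(=O)c1c(C)cc(OC(=O)c2c(C)cc(O)cc2O)cc1OC
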